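(All constants were chosen freely; no experiment stands behind them.)

**Fixed ratios.** The concentration of incoming ligand cannot enter the ratio of any two steps of this flask, since each step is first order in it and it cancels.

    complex with one exchanged + incoming ligand → leaving ligand + complex with two exchanged (k1 = 0.0073 M⁻¹ s⁻¹)
    starting complex + incoming ligand → leaving ligand + complex with one exchanged (k2 = 0.010 M⁻¹ s⁻¹)
    complex with two exchanged + incoming ligand → leaving ligand + complex with three exchanged (k3 = 0.019 M⁻¹ s⁻¹)
    complex with three exchanged + incoming ligand → over-reaction product (k4 = 0.0066 M⁻¹ s⁻¹)

common to all: starting complex 0.050 M; time 3.0 h
- beta: incoming ligand 0.150 M (fed, over 0.80 min)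
- theta: incoming ligand 0.150 M (fed, over 1.5 min)
- epsilon: incoming ligand 0.150 M (fed, over 3.0 min)
- gamma: incoming ligand 0.150 M (fed, over 6.0 min)
- zeta: incoming ligand 0.150 M (fed, over 12 min)

- "hardly changes" means that all values lie within two and a half points (for a concentration: within two and a half percent of the largest)
- run time (beta): 3.0 h

- amount of complex with three exchanged at the end, in percent of the starting complex charged for beta, theta, epsilon, gamma, zeta, in this order
- how that number moves from the first to the last of them (hardly changes / falls all the way / rises all the way / rises, then falls / falls, then rises)

The selectivity factor of the first exchange over the second, for instance, stays 1.37 however the ligand goes in. The mix of complexes therefore depends on one running sum, the exposure, which is c(incoming ligand) integrated over time.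

**Beta against theta.** Beta's dosing time of 0.80 min and theta's of 1.5 min are both shorter than the 7.70 min half-life of starting complex by its own exchange with the whole charge present, so we take the ligand as still unused while it goes in. A feed then gathers half the exposure of a single shot over the same time, and afterwards the flask follows the same path later. We call this delay the feed lag, half the dosing time: 0.400 min for beta and 0.750 min for theta. By this reckoning theta runs 0.350 min behind beta, which is 0.194% of the 3.0 h run, and we expect the two to end alike. Our reckoning stops there: it gives a delay and no height.

**The forecast.** It gives 29.6%, 29.6%, 29.7%, 29.7% and 29.7%, a row that hardly changes, on the grounds that “feeding over a few minutes cannot change selectivity”.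

**What stands.** The flasks end at 29.5% in beta, 29.5% in theta, 29.5% in epsilon, 29.5% in gamma and 29.6% in zeta, a row that hardly changes. Beta's feed lag of 0.400 min and zeta's of 6.00 min, a rough figure as zeta's feed outlasts the 7.70 min half-life of starting complex, are both shorter than the 0.589 h by which beta has half of its turnover into complex with three exchanged behind it. Zeta ends with 3.0% of its incoming ligand left, more than the 2.8% in beta.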